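Atom labels: the carbinol carbon that bears CH2OBz is C1 and that CH2 is C7; round the ring follow C2 (CHOH), C3 (CHOBz), C4=C5 and C6 (CHOBz). On the cyclohexene, C7 and O6 stand cis on neighbouring carbons and O1 is cis to O2. The target is therefore cut back to an oxetan-2-one (O6–C7) fused at C1–C6 and a dioxolane fused at C1–C2. One aldol-lactonisation of an open-chain aldehyde acid makes C1–C6 and O6–C7, closes cyclohexene and beta-lactone, and sets C1 and C6. The precursor, drawn from D-ribonolactone, holds the C7 acid, the C1,C2-acetonide, a C3 silyl ether and a Z-enal ending at C6.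

Key step: step 9

Remarks on the design
- **O3 as a TBS ether until the triol stage.** An allylic ester at C3 could migrate to the neighbouring primary oxygen once that is freed. It would make aldehyde 7 prone to elimination under ylide conditions and would be ionisable by zerovalent palladium. It would also acidify C3–H and act as a leaving group in the amine-rich key step, and the hydride step would strip it anyway.
- **C7 as a methyl ester, cleaved by hydroxide before the aldehyde exists.** The Z-enal therefore never meets palladium, phosphine, a secondary amine or hydroxide.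
- **C1 is erased in step 9,** so epimerisation at C1 anywhere in 4–12 is of no consequence.
- **Stereochemical bookkeeping.** Sugar C3 and C4 of 1 become C2 and C3 of 20 without any bond to them being broken. In step 9, C6 enters on the dioxolane face that C7 occupied in 1.
- **Assumption:** 1, 8, 18 and all reagents named are taken as commercial, including 2-bromo-1-ethylpyridinium tetrafluoroborate and 4-pyrrolidinopyridine.

Step 1
Reactants: 1 2,3-O-isopropylidene-D-ribono-1,4-lactone
Product: 2 5-O-TBS-2,3-O-isopropylidene-D-ribono-1,4-lactone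
Conditions: TBSCl, imidazole, DMF, 0 °C to rt
Reagents that add atoms: tert-butyldimethylsilyl chloride, CC(C)(C)[Si](C)(C)Cl
Why: Imidazole-promoted silylation of the only free (primary) hydroxyl gives a lipophilic lactone that tolerates the aqueous base of the next step, and no stereocentre is touched.

Step 2
Reactants: 2 5-O-TBS-2,3-O-isopropylidene-D-ribono-1,4-lactone
Product: 4 methyl 5-O-TBS-2,3-O-isopropylidene-D-ribonate, via potassium carboxylate 3 (not isolated)
Conditions: KOH (1.0 equiv), THF/H2O, 0 °C; evaporate, toluene azeotrope; MeI, DMF, 0 °C to rt; cold extractive work-up, used crude at once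
Reagents that add atoms: potassium hydroxide, [K+].[OH-]; iodomethane, CI
Why: Saponification of the gamma-lactone followed by SN2 O-alkylation of the dry carboxylate builds the ester under neutral conditions with no acid or base left to catalyse re-closure, and only the acyl C–O bond is broken, so the sugar stereocentres stay as they are.

Step 3
Reactants: 4 methyl 5-O-TBS-2,3-O-isopropylidene-D-ribonate
Product: 5 methyl 4,5-bis-O-TBS-2,3-O-isopropylidene-D-ribonate
Conditions: TBSOTf, 2,6-lutidine, CH2Cl2, −78 to 0 °C
Reagents that add atoms: tert-butyldimethylsilyl triflate, CC(C)(C)[Si](C)(C)OS(=O)(=O)C(F)(F)F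
Why: Silyl triflate with a hindered pyridine base silylates the crowded O3 hydroxyl at low temperature faster than it can attack the ester, which ends the lactonisation risk and installs a base-stable, non-migrating, non-leaving group.

Step 4
Reactants: 5 methyl 4,5-bis-O-TBS-2,3-O-isopropylidene-D-ribonate
Product: 6 methyl 4-O-TBS-2,3-O-isopropylidene-D-ribonate
Conditions: HF·pyridine, pyridine, THF, 0 °C; used directly
Reagents that add atoms: none
Why: Fluoride-mediated desilylation in buffered HF·pyridine distinguishes on steric grounds between the primary and the flanked secondary TBS ether, and the slightly acidic medium suppresses O-to-O silyl migration.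

Step 5
Reactants: 6 methyl 4-O-TBS-2,3-O-isopropylidene-D-ribonate
Product: 7 methyl 4-O-TBS-2,3-O-isopropylidene-5-aldehydo-D-ribonate
Conditions: Dess–Martin periodinane, CH2Cl2, 0 °C to rt
Reagents that add atoms: none
Why: Dess–Martin oxidation stops at the aldehyde under non-basic conditions, so the alpha-silyloxy stereocentre C3 is not epimerised and the beta-alkoxy group is not eliminated.

Step 6
Reactants: 7 methyl 4-O-TBS-2,3-O-isopropylidene-5-aldehydo-D-ribonate; 8 (1,3-dioxolan-2-ylmethyl)triphenylphosphonium bromide
Product: 10 methyl (5Z)-5,6-dideoxy-6-(1,3-dioxolan-2-yl)-4-O-TBS-2,3-O-isopropylidene-D-ribo-hex-5-enonate, via dioxolanylmethylene phosphorane 9 (not isolated)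
Conditions: 8, KN(SiMe3)2 (slightly less than 8), THF, 0 °C; then 7, −78 to 0 °C
Reagents that add atoms: (1,3-dioxolan-2-ylmethyl)triphenylphosphonium bromide (8), [Br-].C1COC(C[P+](c2ccccc2)(c2ccccc2)c2ccccc2)O1
Why: Wittig olefination with a non-stabilised ylide under lithium-free conditions at low temperature runs through the kinetically favoured cis-oxaphosphetane and should give mainly the Z C4=C5 alkene with C6 at the aldehyde oxidation level, and any E isomer can be removed by chromatography at this robust stage.

Step 7
Reactants: 10 methyl (5Z)-5,6-dideoxy-6-(1,3-dioxolan-2-yl)-4-O-TBS-2,3-O-isopropylidene-D-ribo-hex-5-enonate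
Product: 11 (5Z)-5,6-dideoxy-6-(1,3-dioxolan-2-yl)-4-O-TBS-2,3-O-isopropylidene-D-ribo-hex-5-enonic acid
Conditions: LiOH, THF/H2O, 0 °C to rt; cold 1 M HCl to pH 4, EtOAc
Reagents that add atoms: lithium hydroxide, [Li+].[OH-]
Why: Saponification (BAc2) of the activated alpha-alkoxy methyl ester leaves silyl ether, ketal and acetal untouched, and base-induced epimerisation at C1 is harmless because step 9 erases that centre.

Step 8
Reactants: 11 (5Z)-5,6-dideoxy-6-(1,3-dioxolan-2-yl)-4-O-TBS-2,3-O-isopropylidene-D-ribo-hex-5-enonic acid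
Product: 12 (5Z)-5,6-dideoxy-4-O-TBS-2,3-O-isopropylidene-7-oxo-D-ribo-hept-5-enoic acid
Conditions: 10% aq. oxalic acid on SiO2, CH2Cl2, 0 °C to rt, dark; filter, EtOAc wash, dry azeotropically, use at once
Reagents that add atoms: water, O
Why: Mild acid-catalysed acetal hydrolysis cleaves the alkenyl dioxolane, which ionises through a conjugated oxocarbenium ion far more readily than the carboxyl-deactivated acetonide, while the electron-withdrawing O3 disfavours the cationic character at C4 that would let the Z alkene rotate.

Step 9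
Reactants: 12 (5Z)-5,6-dideoxy-4-O-TBS-2,3-O-isopropylidene-7-oxo-D-ribo-hept-5-enoic acid
Product: 15 tricyclic beta-lactone, via acyloxypyridinium salt 13 (not isolated), via acylpyridinium enolate 14 (not isolated)
Conditions: 2-bromo-1-ethylpyridinium tetrafluoroborate, iPr2NEt, 4-pyrrolidinopyridine (cat.), CH2Cl2, −20 to 0 °C, slow addition of 12, high dilution
Reagents that add atoms: none
Why: Proposed new method: the carboxylate of 12 displaces bromide from the pyridinium salt to give 13, 4-pyrrolidinopyridine takes over the acyl group, iPr2NEt removes the C1 proton (directly or by way of the alkoxyketene) to give enolate 14, C1 of 14 adds to the C6 aldehyde, and the aldolate oxygen acylates itself at C7 and expels the catalyst. The closest known reaction type is the nucleophile-catalysed aldol-lactonisation of aldehyde acids and keto acids to carbocycle-fused beta-lactones, which has built fully substituted alpha-amino centres but has not been shown on an alpha,beta-dialkoxy acid or with a conjugated Z-enal as acceptor. The cyclohexene closes by a 6-(enolexo)-exo-trig aldol addition and the oxetanone by a 4-exo-trig acyl substitution. C1 is controlled by the tether, because the enolate is planar within the dioxolane and the short C3–C4=C5 arm on C2 can deliver C6 only to the face on which C3 stands, which makes the dioxolane cis-fused and puts O1 cis to O2 whatever the C1 configuration of 12. C6 is controlled by the four-membered ring, since only the aldolate with O6 cis to C7 can lactonise while the other one reverts by retro-aldol. The step needs 1,2-addition to outrun Z-to-E isomerisation, vinylogous deprotonation at C3 and beta-elimination of O2, and this is secured by the bulky, non-leaving OTBS group beside the enal beta-carbon C4, by the acetonide that holds the C2–O2 bond near the nodal plane of the enolate, and by slow addition at low temperature and high dilution.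

Step 10
Reactants: 15 tricyclic beta-lactone
Product: 16 C6,C7-diol with O3-TBS and O1,O2-acetonide
Conditions: LiAlH4, THF, −20 to 0 °C; Na2SO4·10H2O quench, filter
Reagents that add atoms: none
Why: Hydride reduction attacks the strained acyl carbon C7 of the beta-lactone and gives the 1,3-diol with C7 as CH2OH and O6 retained on C6, so no stereocentre changes.

Step 11
Reactants: 16 C6,C7-diol with O3-TBS and O1,O2-acetonide
Product: 17 C3,C6,C7-triol with O1,O2-acetonide
Conditions: TBAF, THF, 0 °C to rt
Reagents that add atoms: none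
Why: Fluoride cleavage of the last silyl ether frees O3 while the acetonide keeps O1 and O2 masked, which separates the three hydroxyls to be acylated from the two that must stay free.

Step 12
Reactants: 17 C3,C6,C7-triol with O1,O2-acetonide; 18 benzoyl chloride
Product: 19 O3,O6,O7-tribenzoate with O1,O2-acetonide
Conditions: BzCl (excess), pyridine, DMAP (cat.), CH2Cl2, 0 °C to rt
Reagents that add atoms: benzoyl chloride (18), O=C(Cl)c1ccccc1
Why: DMAP-catalysed acylation esterifies the primary C7 hydroxyl and the two allylic secondary hydroxyls at C3 and C6 with retention, since only O–H bonds are broken.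

Step 13
Reactants: 19 O3,O6,O7-tribenzoate with O1,O2-acetonide
Product: 20 [(1R,2R,3R,6R)-3,6-bis(benzoyloxy)-1,2-dihydroxycyclohex-4-en-1-yl]methyl benzoate
Conditions: TFA/H2O, CH2Cl2, 0 °C to rt
Reagents that add atoms: none
Why: Aqueous acid hydrolyses the isopropylidene ketal through the acetone-derived oxocarbenium ion without breaking a ring C–O bond, and acidic rather than basic conditions keep the benzoates from migrating to the freed O1 and O2.

Compound list
1 | 2,3-O-isopropylidene-D-ribono-1,4-lactone | O=C1O[C@H](CO)[C@H]2OC(C)(C)O[C@@H]12 | starting material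
2 | 5-O-(tert-butyldimethylsilyl)-2,3-O-isopropylidene-D-ribono-1,4-lactone | O=C1O[C@H](CO[Si](C)(C)C(C)(C)C)[C@H]2OC(C)(C)O[C@@H]12 | intermediate
3 | potassium 5-O-TBS-2,3-O-isopropylidene-D-ribonate | [K+].[O-]C(=O)[C@@H]1OC(C)(C)O[C@@H]1[C@H](O)CO[Si](C)(C)C(C)(C)C | intermediate
4 | methyl 5-O-TBS-2,3-O-isopropylidene-D-ribonate (free OH on sugar C4 = C3) | COC(=O)[C@@H]1OC(C)(C)O[C@@H]1[C@H](O)CO[Si](C)(C)C(C)(C)C | intermediate
5 | methyl 4,5-bis-O-TBS-2,3-O-isopropylidene-D-ribonate | COC(=O)[C@@H]1OC(C)(C)O[C@@H]1[C@H](O[Si](C)(C)C(C)(C)C)CO[Si](C)(C)C(C)(C)C | intermediate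
6 | methyl 4-O-TBS-2,3-O-isopropylidene-D-ribonate (primary OH free) | COC(=O)[C@@H]1OC(C)(C)O[C@@H]1[C@H](O[Si](C)(C)C(C)(C)C)CO | intermediate
7 | methyl 4-O-TBS-2,3-O-isopropylidene-5-aldehydo-D-ribonate (aldehyde carbon = C4) | COC(=O)[C@@H]1OC(C)(C)O[C@@H]1[C@H](O[Si](C)(C)C(C)(C)C)C=O | intermediate
8 | (1,3-dioxolan-2-ylmethyl)triphenylphosphonium bromide | [Br-].C1COC(C[P+](c2ccccc2)(c2ccccc2)c2ccccc2)O1 | starting material
9 | (1,3-dioxolan-2-ylmethylene)triphenylphosphorane | C1COC(C=P(c2ccccc2)(c2ccccc2)c2ccccc2)O1 | intermediate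
10 | methyl (5Z)-5,6-dideoxy-6-(1,3-dioxolan-2-yl)-4-O-TBS-2,3-O-isopropylidene-D-ribo-hex-5-enonate | COC(=O)[C@@H]1OC(C)(C)O[C@@H]1[C@H](O[Si](C)(C)C(C)(C)C)/C=C\C1OCCO1 | intermediate
11 | (5Z)-5,6-dideoxy-6-(1,3-dioxolan-2-yl)-4-O-TBS-2,3-O-isopropylidene-D-ribo-hex-5-enonic acid | OC(=O)[C@@H]1OC(C)(C)O[C@@H]1[C@H](O[Si](C)(C)C(C)(C)C)/C=C\C1OCCO1 | intermediate
12 | (5Z)-5,6-dideoxy-4-O-TBS-2,3-O-isopropylidene-7-oxo-D-ribo-hept-5-enoic acid (Z-enal acid, key-step precursor) | OC(=O)[C@@H]1OC(C)(C)O[C@@H]1[C@H](O[Si](C)(C)C(C)(C)C)/C=C\C=O | intermediate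
13 | 2-acyloxy-1-ethylpyridinium tetrafluoroborate of acid 12 | CC[n+]1ccccc1OC(=O)[C@@H]1OC(C)(C)O[C@@H]1[C@H](O[Si](C)(C)C(C)(C)C)/C=C\C=O.F[B-](F)(F)F | intermediate
14 | zwitterionic C1 enolate of the 4-pyrrolidinopyridinium acyl salt (C1=C7 exocyclic to the dioxolane) | [O-]C(=C1OC(C)(C)O[C@@H]1[C@H](O[Si](C)(C)C(C)(C)C)/C=C\C=O)[n+]1ccc(cc1)N1CCCC1 | intermediate
15 | tricyclic beta-lactone: cyclohex-4-ene cis-fused to the dioxolane at C1–C2 and to the oxetan-2-one at C1–C6; O1, O2 and O3(TBS) on one face, C7 and O6 on the other | O=C1O[C@@H]2C=C[C@@H](O[Si](C)(C)C(C)(C)C)[C@H]3OC(C)(C)O[C@@]123 | intermediate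
16 | 1-hydroxymethyl-cyclohex-4-ene-1,2,3,6-tetrol 1,2-acetonide 3-TBS ether; CH2OH and 6-OH cis, on the face opposite to O1, O2, O3 | OC[C@@]12OC(C)(C)O[C@@H]1[C@H](O[Si](C)(C)C(C)(C)C)C=C[C@H]2O | intermediate
17 | 1-hydroxymethyl-cyclohex-4-ene-1,2,3,6-tetrol 1,2-acetonide (C3, C6, C7 triol; same faces as 16) | OC[C@@]12OC(C)(C)O[C@@H]1[C@H](O)C=C[C@H]2O | intermediate
18 | benzoyl chloride | O=C(Cl)c1ccccc1 | starting material
19 | O3,O6,O7-tribenzoate of 17 (1,2-acetonide retained) | O=C(OC[C@@]12OC(C)(C)O[C@@H]1[C@H](OC(=O)c1ccccc1)C=C[C@H]2OC(=O)c1ccccc1)c1ccccc1 | intermediate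
20 | [(1R,2R,3R,6R)-3,6-bis(benzoyloxy)-1,2-dihydroxycyclohex-4-en-1-yl]methyl benzoate | O=C(OC[C@@]1(O)[C@H](O)[C@H](OC(=O)c2ccccc2)C=C[C@H]1OC(=O)c1ccccc1)c1ccccc1 | target

Total step count: 13. Longest linear sequence: 13 steps (1 to 20).

Steps most likely to fail

**1. Step 9.**
- What may go wrong:
  - Z-to-E isomerisation of the enal through reversible conjugate addition of the amines. The E isomer cannot cyclise.
  - Vinylogous deprotonation at C3.
  - Sluggish enolisation of the hindered tertiary C1–H.
  - Intermolecular acylation in place of ring closure.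
- Fallback, by known chemistry, setting out from 10 and coming back at 16:
  - The acetal of 10 is cleaved as in step 8 to the Z-enal methyl ester F1.
  - LiN(SiMe3)2 in THF at −78 °C generates the lithium ester enolate. Dioxolane-4-carboxylate enolates are a known class that holds at this temperature.
  - The enolate closes onto the aldehyde in an intramolecular aldol addition to the bicyclic beta-hydroxy ester F2.
  - C1 is again fixed by the tether, whereas C6 then rests on the lithium chelate and on separation of epimers.
  - LiAlH4 reduces the ester of F2 to diol 16.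

**2. Step 8.**
- What may go wrong: acid-induced Z-to-E isomerisation while the acetal is opened, or partial loss of the acetonide or the silyl ether if the cleavage has to be forced.
- Fallback, setting out from 7 and coming back at 12; it makes the aldehyde by neutral oxidation instead of hydrolysis:
  - Stork–Zhao olefination of 7 with (iodomethyl)triphenylphosphonium iodide and NaN(SiMe3)2 in THF/DMPU at −78 °C gives the Z-vinyl iodide F3.
  - Stille coupling with (tributylstannyl)methanol under Pd(PPh3)4 gives the Z-allylic alcohol F4 with retention of geometry. Zerovalent palladium does not ionise the allylic silyl ether.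
  - LiOH at 0 °C gives the hydroxy acid F5.
  - Dess–Martin oxidation of F5 gives 12.

**3. Step 2.**
- What may go wrong: re-closure of the gamma-lactone with loss of methanol during alkylation, work-up or concentration of the hydroxy ester.
- Fallback, setting out from 2 and coming back at 5; it protects O3 before any ester exists:
  - After the KOH opening, the dry salt 3 is persilylated (TBSCl, imidazole, DMF) to the silyl ester bis-silyl ether F6.
  - K2CO3 in aqueous MeOH cleaves only the silyl ester and gives the acid F7.
  - MeI and K2CO3 in DMF convert F7 into 5.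

Further compounds
F1 | step 9 | methyl (5Z)-5,6-dideoxy-4-O-TBS-2,3-O-isopropylidene-7-oxo-D-ribo-hept-5-enoate | COC(=O)[C@@H]1OC(C)(C)O[C@@H]1[C@H](O[Si](C)(C)C(C)(C)C)/C=C\C=O
F2 | step 9 | methyl 6-hydroxy-1,2-O-isopropylidene-3-O-TBS-cyclohex-4-ene-1-carboxylate (CO2Me and 6-OH cis, opposite to O1, O2, O3) | COC(=O)[C@@]12OC(C)(C)O[C@@H]1[C@H](O[Si](C)(C)C(C)(C)C)C=C[C@H]2O
F3 | step 8 | methyl (5Z)-5,6-dideoxy-6-iodo-4-O-TBS-2,3-O-isopropylidene-D-ribo-hex-5-enonate | COC(=O)[C@@H]1OC(C)(C)O[C@@H]1[C@H](O[Si](C)(C)C(C)(C)C)/C=C\I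
F4 | step 8 | methyl (5Z)-5,6-dideoxy-4-O-TBS-2,3-O-isopropylidene-D-ribo-hept-5-enonate (7-OH free) | COC(=O)[C@@H]1OC(C)(C)O[C@@H]1[C@H](O[Si](C)(C)C(C)(C)C)/C=C\CO
F5 | step 8 | (5Z)-5,6-dideoxy-4-O-TBS-2,3-O-isopropylidene-D-ribo-hept-5-enonic acid (7-OH free) | OC(=O)[C@@H]1OC(C)(C)O[C@@H]1[C@H](O[Si](C)(C)C(C)(C)C)/C=C\CO
F6 | step 2 | tert-butyldimethylsilyl 4,5-bis-O-TBS-2,3-O-isopropylidene-D-ribonate | CC(C)(C)[Si](C)(C)OC(=O)[C@@H]1OC(C)(C)O[C@@H]1[C@H](O[Si](C)(C)C(C)(C)C)CO[Si](C)(C)C(C)(C)C
F7 | step 2 | 4,5-bis-O-TBS-2,3-O-isopropylidene-D-ribonic acid | OC(=O)[C@@H]1OC(C)(C)O[C@@H]1[C@H](O[Si](C)(C)C(C)(C)C)CO[Si](C)(C)C(C)(C)C
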